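I choose to reckon what this flask loses, not what it makes, and to take the over-reaction product as the remainder. Starting material is fed over 6.0 s into a stirred solution holding a little protic impurity, as in the earlier zeta and alpha runs.

| setting | zeta | alpha | flask |
|---|---|---|---|
| starting material | 0.25 M (fed, over 6.0 s) | 0.55 M (fed, over 6.0 s) | 0.37 M (fed, over 6.0 s) |
| protic impurity | 0.037 M | 0.037 M | 0.0370 M |
| remark | run made earlier; the fed solution adds 0.10 times the starting volume | run made earlier; the fed solution adds 0.10 times the starting volume | the fed solution adds 0.10 times the starting volume |
| time |  |  | 25 min |

| run | time / min | starting material / % | over-reaction product / % | target / % |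
|---|---|---|---|---|
| zeta | 2.00 | 7.3 | 49.1 | 7.4 |
| zeta | 5.00 | 2.9 | 74.3 | 2.8 |
| zeta | 10.0 | 0.6 | 82.9 | 1.3 |
| zeta | 15.0 | 0 | 85.3 | 1.6 |
| zeta | 20.0 | 2.2 | 85.8 | 0.4 |
| alpha | 1.50 | 8.5 | 43.0 | 9.9 |
| alpha | 3.00 | 5.3 | 67.1 | 4.9 |
| alpha | 6.00 | 2.2 | 85.1 | 2.5 |
| alpha | 10.0 | 0 | 90.8 | 0.4 |
| alpha | 20.0 | 0 | 91.6 | 0.1 |

(each reading ± 1 percentage point)

- amounts are per litre of the starting volume; all of the dose is in the solution fed
- the analysis behind the earlier runs scatters by 1 percentage point, standard deviation
- the reaction counts as stopped when no species that holds the starting material changes by six tenths of a point or more over the second half of the time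
- a reading of target is of its free form alone
- a reading of starting material is of its free form alone

- why nothing more happens at 25 min, or that something still does (forward and back rates have come level / all of the starting material has reacted / it is still moving)
- conversion of starting material at 25 min
- amount of over-reaction product at 25 min, in percent of the starting material charged

The late readings look contradictory: zeta and alpha held the same 0.037 M of protic impurity, yet at 20.0 min the over-reaction product of zeta falls short of the charge by 14.2 % and that of alpha by 8.40 %. Per litre, however, those shortfalls are 0.0355 M and 0.0462 M. Zeta's is close to the impurity and alpha's somewhat higher than it, with readings that scatter by 1 percentage point. So the percentage differs mainly because the charge differs.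

I therefore carry one quantity, 10.0 % for this flask: the impurity toll, [protic impurity]/[starting material], the share of the charge lost one for one. My reckoning leaves 90.0 % of over-reaction product. Alpha already reads 0 % of starting material at 10.0 min, earlier than the asked 25 min.

The forecast says all of the starting material has reacted, with conversion 100 % (96 % to 100 %) and over-reaction product 89.7 % (87.5 % to 91.5 %). It reads the gap as “roughly a fixed molar loss matching the 0.037 M protic impurity”, allows a small extra, and so stands 0.3 points under my figure.

In the flask at 25 min, all of the starting material has reacted, with conversion >99.9 % and over-reaction product 90.0 %.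

    target → over-reaction product (k = 0.0344 /s)
    starting material ⇌ target (K = 1.10, k = 0.154 /s)
    target ⇌ isomer of the product B (K = 0.140, k = 0.0323 /s)
    starting material + protic impurity → quenched substrate (k = 13.0 /M/s)
    target ⇌ isomer of the product A (k = 0.0542 /s)
    starting material ⇌ isomer of the product A (K = 2.58, k = 0.0685 /s)

In this flask the quenched substrate stands at 10.0 % at 25.0 min, against a toll of 10.0 %. It already stands at 10.0 % at 0.100 min, when the protic impurity, the limiting reagent of the quench, is down to 0.0263 % of its own charge. The loss in this flask is thus taken during the feed, and over-reaction product, 1.45 % at that moment, stands at 89.5 % at 12.5 min. A neighbouring flask holds 0.93 M of starting material with the same impurity, so its toll is 3.98 % and the remainder 96.0 %. That neighbouring flask gives 3.98 % of quenched substrate and 96.0 % of over-reaction product.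

The numbers in the tables stem from a simulated flask with made-up constants; noise was put on by code.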